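The readings are simulated for an exercise, noise included.

I began from amounts: a percentage hides what a flask holds, so I turned the target readings into molar amounts, c(target).

common to all: gas phase 23 mM (held)
- delta: solid substrate 0.40 M; run made earlier
- alpha: solid substrate 2.6 M; run made earlier
- blue: solid substrate 2.0 M; time 10 h
- green: solid substrate 1.0 M; time 10 h
- grey: solid substrate 1.5 M; time 10 h
- violet: solid substrate 0.50 M; time 10 h
- amber: solid substrate 0.30 M; time 10 h

| run | time / h | target / % | solid substrate / % |
|---|---|---|---|
| delta | 1.00 | 2.7 | 66.7 |
| delta | 2.00 | 5.7 | 45.6 |
| delta | 3.00 | 11.1 | 31.1 |
| delta | 4.00 | 16.5 | 17.1 |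
| delta | 5.00 | 21.2 | 4.4 |
| delta | 6.00 | 24.7 | 0.1 |
| delta | 8.00 | 31.8 | 0 |
| alpha | 1.00 | 0 | 94.1 |
| alpha | 2.00 | 0.5 | 91.7 |
| alpha | 3.00 | 1.1 | 89.4 |
| alpha | 4.00 | 2.2 | 88.0 |
| alpha | 5.00 | 2.4 | 85.9 |
| alpha | 6.00 | 3.8 | 83.6 |
| alpha | 8.00 | 5.5 | 80.9 |

(each reading ± 0.5 percentage points)

- given per volume of solution although it is solid: solid substrate
- the numbers in the tables scatter with a standard deviation of 0.5 percentage points
- at the start none of the gas phase is in solution
- at the start none of the solid substrate is in solution
- what has only dissolved of solid substrate counts as not reacted

* ranking by amount of target, in percent of the solid substrate charged, from high to low, at 10 h (blue / green / grey / violet / amber)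
* the amount of target, in percent of the solid substrate charged of the flask you put first, at 10 h
* the amount of target, in percent of the solid substrate charged of the flask you put last, at 10 h

First question: did the charge change the rate? Between its second and fifth readings the delta run gained 0.0207 M/h. Between its third and seventh readings the alpha run gained 0.0229 M/h. That is a rate ratio of 1.11 against a charge ratio of 6.50, so while solid stood, target grew at zero order in the charge. I carried the alpha line forward to the asked time and called the result the molar take, the c(target) of a flask that still holds solid at that time: 0.189 M.

Second question: which flasks kept solid? The alpha run lost 0.0490 M/h of solid substrate. Extended to 10 h, I reckoned its loss at 0.595 M, which is less than the green charge but more than the violet charge. So I divided the take by the charge: green 18.9%, grey 12.6%, blue 9.44%.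

Third question: what of amber and violet? After its solid fell to 0.1%, the delta run gained 0.0142 M/h, slower than before, so I did not apply the take to them.

The forecast ranked amber > violet > green > grey > blue. It gave 42% (36% to 50%) for the first flask and 9.3% (8.3% to 10.3%) for the last, reasoning that “substrate passes through an intermediate”. Its blue figure lay slightly below mine.

The simulation gave amber > violet > green > grey > blue, with amber at 35.8% and blue at 8.48%.

    gas phase ⇌ dissolved gas, rate k1*(csat - [dissolved gas]) (kL = 4.50 /h)
    starting material + dissolved gas → target (k = 6.10 /M/h)
    starting material → side product (k = 0.110 /h)
    target → over-reaction product (k = 0.0400 /h)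
    solid substrate ⇌ starting material, rate k5*(cs5 - [starting material]) while solid is left; crystals form when [starting material] > cs5 (solubility = 0.280 M, k = 0.620 /h)

Amber came in 6.2 percentage points under the forecast. Blue held 0.170 M of target and green 0.170 M, nearly equal, and both fell short of my take of 0.189 M. Solid still stood in both at 10.0 h, at 69.6% in blue and 39.1% in green. Part of what held the target of blue down was the low solubility of starting material, which also sets how fast it dissolves: without it, blue gave 22.2% of target instead of 8.48%.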